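The earlier runs and the new flask come from a simulation for substances that don't exist.

Take the leftover first: the noon readings average 0.534 of the charge as target, so 0.466 of it sits somewhere the readings don't show.

| flask | substrate | enzyme | remark | time |
|---|---|---|---|---|
| noon | 0.045 M | 34 µM | run made earlier |  |
| dawn | 0.045 M | 23 µM | run made earlier |  |
| midnight | 0.045 M | 51 µM | run made earlier |  |
| summer | 0.068 M | 34 µM | run made earlier |  |
| larch | 0.045 M | 34 µM | a closed flask charged with all of it at once and left for 20 h | 20 h |
| elm | 0.045 M | 34 µM | a single well-mixed tank run continuously and read at steady state, 20 h in it on average |  |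
| cedar | 0.045 M (fed, over 16.0 h) | 34 µM | all but substrate at the start; substrate goes in evenly over 16.0 h, the run ends at 20 h | 20 h |

| run | time / h | target / % |
|---|---|---|
| noon | 4.00 | 55 |
| noon | 8.00 | 53 |
| noon | 12.0 | 56 |
| noon | 15.0 | 53 |
| noon | 20.0 | 50 |
| dawn | 3.00 | 47 |
| dawn | 6.00 | 46 |
| dawn | 10.0 | 43 |
| dawn | 12.0 | 47 |
| dawn | 15.0 | 48 |
| midnight | 3.00 | 60 |
| midnight | 6.00 | 62 |
| midnight | 10.0 | 65 |
| midnight | 12.0 | 61 |
| midnight | 15.0 | 61 |
| summer | 1.33 | 49 |
| summer | 2.50 | 55 |
| summer | 5.00 | 44 |
| summer | 8.00 | 51 |
| summer | 15.0 | 49 |

(scatter of a reading: 2 percentage points)

- the stated concentrations are those of everything mixed, before any reaction; amounts are the same in each set-up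
- the numbers in the tables scatter by 2 percentage points (one standard deviation)
- the feed brings no volume worth counting
- the earlier runs were made in a closed, stirred flask

- order of the set-ups by the amount of target at the outlet or at the end, in percent of the substrate put in, highest first (larch / elm / cedar)
- amount of target at the outlet or at the end, in percent of the substrate put in, larch
- amount of target at the outlet or at the end, in percent of the substrate put in, elm
- amount of target at the outlet or at the end, in percent of the substrate put in, cedar

Here is my own reckoning. The readings are flat, so target is safe late and the loss happens early, beside substrate. Count steps: an enzyme step turns one substrate into one target, and a loss step, on the harsher guess, takes one substrate and one target. The drain ratio, loss steps per enzyme step over a whole run (the inverse of a selectivity factor), is then (1−y)/(1+y) for a final target fraction y, here 0.304.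

From above: if substrate were its own partner in the loss, thin substrate in elm and cedar spares the charge, so the top of my bracket is the whole charge as target. From below: if target is the partner, the momentary ratio is proportional to the target fraction, and I take the factor as 1.14, so that the ratio grows from zero to twice its mean. Elm sits at that end state throughout, giving 0.388, while cedar climbs larch's path to 0.534.

To tighten this, summer and dawn carry nearly the same substrate per enzyme, yet summer reads 0.496 against 0.462. I read that as a thicker charge favouring the enzyme, so I expect thin substrate to favour it less. I commit to larch at 0.534, with elm and cedar under their low marks.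

The forecast says cedar > elm > larch, with larch 53%, elm 88% and cedar 90%, on the ground that “Elm and cedar both hold substrate very low”. That puts elm above its low mark and cedar above its own, towards the top of the bracket.

The flasks give larch > cedar > elm: larch 54.3%, elm 29.9%, cedar 41.7%. Elm and cedar land under the low marks.

    substrate + enzyme → target + enzyme, rate k1*[substrate]^1.5*[enzyme]/(1 + ([substrate]/Kh1)^1.5) (0.0877 M, k = 81.3 M⁻¹·⁵ s⁻¹)
    substrate + target → side product (k = 0.00549 M⁻¹ s⁻¹)

Larch's drain ratio comes to 0.296. Now take the neighbouring flask, larch with 0.11 M of substrate. Read off the noon and summer readings, the ratio goes with the charge to the power 0.251, so the neighbouring flask's ratio reckons to 0.380 and its target to 0.449 of the charge. The neighbouring flask holds 39.7% as target, a drain ratio of 0.432.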